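**Retrosynthetic overview**
1. The two acyl groups go on last: the target comes from a macrocyclic 8α‑hydroxy‑9β‑silyloxy germacranolide and (2S,3S)‑epoxyangelic acid (Sharpless route from methyl angelate).
2. Key step: the C7–C8 bond of the ten‑membered ring is formed by a SmI2 ketyl‑radical 10‑exo cyclisation of a C8 aldehyde onto a 3‑(methoxymethyl)butenolide; loss of methoxide from the samarium enolate unveils the methylene lactone, and C7 and C8 are set here.
3. The butenolide comes from a (Z)‑iodoallylic alcohol by CO insertion, and that from a propargylic alcohol made by catalytic asymmetric alkynylation of an (E)‑enal (sets C6).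
4. The (E)‑C4=C5 olefin comes from Cp2ZrCl2‑catalysed carboalumination of a terminal alkyne; the (Z)‑C1=C10 olefin with C8/C9 comes from a Z‑selective Wittig reaction of an α‑silyloxy methyl ketone made from (R)‑but‑3‑ene‑1,2‑diol.
5. Ring order: oxirane (separate fragment) and butenolide first, then the ten‑membered carbocycle in the radical step.

Assumption: "(S,S)‑ProPhenol" denotes the ligand enantiomer that adds the alkynyl group to the Si face of the enal (checked by Mosher analysis of the carbinol; the antipode is used otherwise).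

Atom labels C1–C15 used below are germacrane numbers (lactone carbonyl C12, exo‑methylene C13).

**Route**

Step 1
Reactants: 1 (R)-but-3-ene-1,2-diol
Product: 2 (R)-3,4-bis(triethylsilyloxy)but-1-ene
Conditions: Et3SiCl, imidazole, DMF, 0 °C to rt
Reagents that add atoms: chlorotriethylsilane, CC[Si](CC)(CC)Cl
Why: Standard silyl ether formation on both hydroxyls; the stereocentre (future C9) is not touched.

Step 2
Reactants: 2 (R)-3,4-bis(triethylsilyloxy)but-1-ene
Product: 3 (S)-3,4-bis(triethylsilyloxy)butan-2-one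
Conditions: PdCl2(quinox) (5 mol%; quinox = 2-(4,5-dihydro-1,3-oxazol-2-yl)quinoline), AgSbF6 (12 mol%), aq. t-BuOOH, CH2Cl2, 0 °C to rt
Reagents that add atoms: tert-butyl hydroperoxide, CC(C)(C)OO
Why: Peroxide-mediated, catalyst-controlled Tsuji–Wacker oxidation of a protected allylic alcohol gives the methyl ketone without epimerisation; the descriptor changes from R to S only through CIP priorities.

Step 3
Reactants: 4 5-iodopent-1-yne
Product: 5 (pent-4-yn-1-yl)triphenylphosphonium iodide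
Conditions: PPh3, MeCN, reflux
Reagents that add atoms: triphenylphosphine, c1ccc(cc1)P(c1ccccc1)c1ccccc1
Why: SN2 quaternisation of the phosphine by a primary iodide.

Step 4
Reactants: 5 (pent-4-yn-1-yl)triphenylphosphonium iodide; 3 (S)-3,4-bis(triethylsilyloxy)butan-2-one
Product: 7 (2R,3Z)-3-methyl-1,2-bis(triethylsilyloxy)oct-3-en-7-yne, via (pent-4-yn-1-ylidene)triphenylphosphorane 6 (not isolated)
Conditions: NaN(SiMe3)2 (1.0 equiv), THF, −78 °C; then 3, −78 °C to rt
Reagents that add atoms: none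
Why: Wittig olefination in Still's Z-selective variant: non-stabilised ylides and α-alkoxy ketones give Z-trisubstituted allylic ethers, so C9 ends cis to the C2 chain, and the C9 stereocentre is carried in from 3.

Step 5
Reactants: 7 (2R,3Z)-3-methyl-1,2-bis(triethylsilyloxy)oct-3-en-7-yne
Product: 10 (2E,6Z,8R)-3,7-dimethyl-8,9-bis(triethylsilyloxy)nona-2,6-dien-1-ol, via alkenyl(dimethyl)alane 8 (not isolated), via lithium alkenyl(butyl)dimethylalanate 9 (not isolated)
Conditions: Me3Al, Cp2ZrCl2 (20 mol%), H2O (1 equiv), CH2Cl2, −20 °C; evaporate excess Me3Al; n-BuLi, THF, −78 °C; (CH2O)n, to rt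
Reagents that add atoms: trimethylaluminium, C[Al](C)C; formaldehyde (from paraformaldehyde), C=O
Why: Negishi carboalumination catalysed by Cp2ZrCl2 adds methyl and aluminium syn across the terminal alkyne (methyl to the internal carbon), and hydroxymethylation of the alanate with retention gives the E-trisubstituted allylic alcohol (C4=C5).

Step 6
Reactants: 10 (2E,6Z,8R)-3,7-dimethyl-8,9-bis(triethylsilyloxy)nona-2,6-dien-1-ol
Product: 11 (2E,6Z,8R)-3,7-dimethyl-8,9-bis(triethylsilyloxy)nona-2,6-dienal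
Conditions: MnO2, CH2Cl2, rt
Reagents that add atoms: none
Why: Chemoselective allylic oxidation with MnO2; olefin geometry and silyl ethers are unaffected.

Step 7
Reactants: 11 (2E,6Z,8R)-3,7-dimethyl-8,9-bis(triethylsilyloxy)nona-2,6-dienal; 12 3-methoxyprop-1-yne
Product: 14 (4R,5E,9Z,11R)-1-methoxy-6,10-dimethyl-11,12-bis(triethylsilyloxy)dodeca-5,9-dien-2-yn-4-ol, via methyl(3-methoxyprop-1-yn-1-yl)zinc 13 (not isolated)
Conditions: Me2Zn, (S,S)-ProPhenol (20 mol%), Ph3P=O (40 mol%), toluene, 0 to 4 °C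
Reagents that add atoms: none
Why: Trost ProPhenol/Me2Zn alkynylation of an enal; the alkynylzinc adds to the Si face of the aldehyde and sets C6 as R.

Step 8
Reactants: 14 (4R,5E,9Z,11R)-1-methoxy-6,10-dimethyl-11,12-bis(triethylsilyloxy)dodeca-5,9-dien-2-yn-4-ol
Product: 16 (2Z,4R,5E,9Z,11R)-2-iodo-1-methoxy-6,10-dimethyl-11,12-bis(triethylsilyloxy)dodeca-2,5,9-trien-4-ol, via cyclic sodium vinylalanate 15 (not isolated)
Conditions: NaAlH2(OCH2CH2OMe)2, THF, −20 to 0 °C; EtOAc; then I2, THF, −78 °C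
Reagents that add atoms: iodine, II
Why: Hydroxyl-directed trans-hydroalumination of the propargylic alcohol puts H on C7 and Al on C11 in a five-membered alanate, and iodinolysis with retention gives the (Z)-iodide; it is run cold so the β-methoxy group is not eliminated to an allene.

Step 9
Reactants: 16 (2Z,4R,5E,9Z,11R)-2-iodo-1-methoxy-6,10-dimethyl-11,12-bis(triethylsilyloxy)dodeca-2,5,9-trien-4-ol
Product: 17 (5R)-5-[(1E,5Z,7R)-2,6-dimethyl-7,8-bis(triethylsilyloxy)octa-1,5-dien-1-yl]-3-(methoxymethyl)furan-2(5H)-one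
Conditions: PdCl2(PPh3)2 (5 mol%), CO (1 atm), K2CO3, THF, rt
Reagents that add atoms: carbon monoxide, [C-]#[O+]
Why: Carbonylative lactonisation catalysed by PdCl2(PPh3)2: zerovalent palladium formed in the flask inserts into the C–I bond, CO inserts, and the cis hydroxyl captures the acyl group to close the butenolide; C6 is untouched.

Step 10
Reactants: 17 (5R)-5-[(1E,5Z,7R)-2,6-dimethyl-7,8-bis(triethylsilyloxy)octa-1,5-dien-1-yl]-3-(methoxymethyl)furan-2(5H)-one
Product: 18 (2R,3Z,7E)-8-[(2R)-4-(methoxymethyl)-5-oxo-2,5-dihydrofuran-2-yl]-3,7-dimethyl-2-(triethylsilyloxy)octa-3,7-dienal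
Conditions: (COCl)2, DMSO, CH2Cl2, −78 to −40 °C; then i-Pr2NEt, −78 to −30 °C; cold pH 7 work-up, used at once
Reagents that add atoms: none
Why: Swern oxidation converts a primary triethylsilyl ether directly into the aldehyde (chloride-assisted desilylation at the chlorosulfonium stage) while the secondary silyl ether and the methyl ether survive, and the cold amine quench limits epimerisation at C9.

Step 11
Reactants: 18 (2R,3Z,7E)-8-[(2R)-4-(methoxymethyl)-5-oxo-2,5-dihydrofuran-2-yl]-3,7-dimethyl-2-(triethylsilyloxy)octa-3,7-dienal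
Product: 20 (3aR,4R,5R,6Z,10E,11aR)-4-hydroxy-6,10-dimethyl-3-methylidene-5-(triethylsilyloxy)-3a,4,5,8,9,11a-hexahydrocyclodeca[b]furan-2(3H)-one, via diiodosamarium lactone enolate 19 (not isolated)
Conditions: SmI2 (2.5 equiv, THF), slow addition of 18 to a final 0.003 M, −78 °C; then 0 °C; pH 7 phosphate buffer at −20 °C
Reagents that add atoms: none
Why: Proposed new method: SmI2 reduces the aldehyde first to the C8 ketyl radical, which adds 10-exo-trig to the electron-poor C7 of the butenolide on the face anti to the C6–C5 bond (sets C7, trans lactone) with the samarium-bound ketyl oxygen expected anti to the C9 silyloxy group (sets C8, not secured), and a second SmI2 reduces the α-lactone radical to a trivalent samarium enolate that expels methoxide to give the exo-methylene; the closest known reaction types are SmI2 ketyl–olefin cyclisations onto unsaturated esters and lactones (medium rings included) and β-eliminations from samarium enolates, helped here by the Z and E olefins that pre-organise the chain.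

Step 12
Reactants: 21 methyl (2Z)-2-methylbut-2-enoate (methyl angelate)
Product: 22 (2Z)-2-methylbut-2-en-1-ol
Conditions: i-Bu2AlH (2.2 equiv), CH2Cl2, −78 to 0 °C
Reagents that add atoms: none
Why: 1,2-Reduction of the enoate by the aluminium hydride keeps the Z olefin.

Step 13
Reactants: 22 (2Z)-2-methylbut-2-en-1-ol
Product: 23 [(2R,3S)-2,3-dimethyloxiran-2-yl]methanol
Conditions: Ti(OiPr)4, D-(−)-diethyl tartrate, t-BuOOH, 4 Å molecular sieves, CH2Cl2, −20 °C
Reagents that add atoms: tert-butyl hydroperoxide, CC(C)(C)OO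
Why: Sharpless asymmetric epoxidation: D-(−)-tartrate epoxidises (Z)-2-alkenols on the face that gives the (2R,3S)-epoxy alcohol, and syn oxygen transfer keeps the C3 methyl cis to the CH2OH group.

Step 14
Reactants: 23 [(2R,3S)-2,3-dimethyloxiran-2-yl]methanol
Product: 24 (2S,3S)-2,3-dimethyloxirane-2-carboxylic acid
Conditions: RuCl3 (2 mol%), NaIO4, CCl4/MeCN/H2O, 0 °C to rt
Reagents that add atoms: sodium periodate, [Na+].[O-]I(=O)(=O)=O; water, O
Why: Sharpless RuO4 oxidation of an epoxy alcohol to the glycidic acid leaves the oxirane intact; C2 becomes S only through CIP priorities.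

Step 15
Reactants: 20 (3aR,4R,5R,6Z,10E,11aR)-4-hydroxy-6,10-dimethyl-3-methylidene-5-(triethylsilyloxy)-3a,4,5,8,9,11a-hexahydrocyclodeca[b]furan-2(3H)-one; 24 (2S,3S)-2,3-dimethyloxirane-2-carboxylic acid
Product: 26 (3aS,4R,5R,6Z,10E,11aR)-6,10-dimethyl-3-methylidene-2-oxo-5-(triethylsilyloxy)-2,3,3a,4,5,8,9,11a-octahydrocyclodeca[b]furan-4-yl (2S,3S)-2,3-dimethyloxirane-2-carboxylate, via mixed trichlorobenzoic anhydride 25 (not isolated)
Conditions: 24, 2,4,6-Cl3C6H2COCl, Et3N, THF, 0 °C; then 20, DMAP, toluene, rt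
Reagents that add atoms: none
Why: Yamaguchi esterification acylates the only free hydroxyl (C8) with retention and fast enough to outrun translactonisation.

Step 16
Reactants: 26 (3aS,4R,5R,6Z,10E,11aR)-6,10-dimethyl-3-methylidene-2-oxo-5-(triethylsilyloxy)-2,3,3a,4,5,8,9,11a-octahydrocyclodeca[b]furan-4-yl (2S,3S)-2,3-dimethyloxirane-2-carboxylate
Product: 28 (3aS,4R,5R,6Z,10E,11aR)-5-acetoxy-6,10-dimethyl-3-methylidene-2-oxo-2,3,3a,4,5,8,9,11a-octahydrocyclodeca[b]furan-4-yl (2S,3S)-2,3-dimethyloxirane-2-carboxylate (CNP0304643.2), via 9-hydroxy 8-epoxyangelate 27 (not isolated)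
Conditions: HF·pyridine, pyridine, THF, 0 °C; then Ac2O, DMAP, 0 °C to rt
Reagents that add atoms: acetic anhydride, CC(=O)OC(C)=O
Why: Buffered fluoride desilylation followed in the same flask by DMAP-catalysed acetylation of the freed C9 hydroxyl; no stereocentre is touched.

**Compound list**

1 | (R)-but-3-ene-1,2-diol | C=C[C@@H](O)CO | starting material
2 | (R)-3,4-bis(triethylsilyloxy)but-1-ene | C=C[C@@H](O[Si](CC)(CC)CC)CO[Si](CC)(CC)CC | intermediate
3 | (S)-3,4-bis(triethylsilyloxy)butan-2-one | CC(=O)[C@@H](O[Si](CC)(CC)CC)CO[Si](CC)(CC)CC | intermediate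
4 | 5-iodopent-1-yne | C#CCCCI | starting material
5 | (pent-4-yn-1-yl)triphenylphosphonium iodide | C#CCCC[P+](c1ccccc1)(c1ccccc1)c1ccccc1.[I-] | intermediate
6 | (pent-4-yn-1-ylidene)triphenylphosphorane (not isolated) | C#CCCC=P(c1ccccc1)(c1ccccc1)c1ccccc1 | intermediate
7 | (2R,3Z)-3-methyl-1,2-bis(triethylsilyloxy)oct-3-en-7-yne | C#CCC/C=C(/C)[C@@H](O[Si](CC)(CC)CC)CO[Si](CC)(CC)CC | intermediate
8 | dimethyl[(1E,5Z,7R)-2,6-dimethyl-7,8-bis(triethylsilyloxy)octa-1,5-dien-1-yl]alane (not isolated) | C[Al](C)/C=C(\C)CC/C=C(/C)[C@@H](O[Si](CC)(CC)CC)CO[Si](CC)(CC)CC | intermediate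
9 | lithium butyl(dimethyl)[(1E,5Z,7R)-2,6-dimethyl-7,8-bis(triethylsilyloxy)octa-1,5-dien-1-yl]alanate (not isolated) | [Li+].CCCC[Al-](C)(C)/C=C(\C)CC/C=C(/C)[C@@H](O[Si](CC)(CC)CC)CO[Si](CC)(CC)CC | intermediate
10 | (2E,6Z,8R)-3,7-dimethyl-8,9-bis(triethylsilyloxy)nona-2,6-dien-1-ol | OC/C=C(\C)CC/C=C(/C)[C@@H](O[Si](CC)(CC)CC)CO[Si](CC)(CC)CC | intermediate
11 | (2E,6Z,8R)-3,7-dimethyl-8,9-bis(triethylsilyloxy)nona-2,6-dienal | O=C/C=C(\C)CC/C=C(/C)[C@@H](O[Si](CC)(CC)CC)CO[Si](CC)(CC)CC | intermediate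
12 | 3-methoxyprop-1-yne (methyl propargyl ether) | C#CCOC | starting material
13 | methyl(3-methoxyprop-1-yn-1-yl)zinc (not isolated) | C[Zn]C#CCOC | intermediate
14 | (4R,5E,9Z,11R)-1-methoxy-6,10-dimethyl-11,12-bis(triethylsilyloxy)dodeca-5,9-dien-2-yn-4-ol | COCC#C[C@H](O)/C=C(\C)CC/C=C(/C)[C@@H](O[Si](CC)(CC)CC)CO[Si](CC)(CC)CC | intermediate
15 | cyclic sodium vinylalanate (1,2-oxaluminole ate complex: Al on C11, bound to the C6 oxygen, two 2-methoxyethoxy ligands; not isolated) | [Na+].COCCO[Al-]1(OCCOC)O[C@H](/C=C(\C)CC/C=C(/C)[C@@H](O[Si](CC)(CC)CC)CO[Si](CC)(CC)CC)C=C1COC | intermediate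
16 | (2Z,4R,5E,9Z,11R)-2-iodo-1-methoxy-6,10-dimethyl-11,12-bis(triethylsilyloxy)dodeca-2,5,9-trien-4-ol | COC/C(I)=C/[C@H](O)/C=C(\C)CC/C=C(/C)[C@@H](O[Si](CC)(CC)CC)CO[Si](CC)(CC)CC | intermediate
17 | (5R)-5-[(1E,5Z,7R)-2,6-dimethyl-7,8-bis(triethylsilyloxy)octa-1,5-dien-1-yl]-3-(methoxymethyl)furan-2(5H)-one | COCC1=C[C@H](OC1=O)/C=C(\C)CC/C=C(/C)[C@@H](O[Si](CC)(CC)CC)CO[Si](CC)(CC)CC | intermediate
18 | (2R,3Z,7E)-8-[(2R)-4-(methoxymethyl)-5-oxo-2,5-dihydrofuran-2-yl]-3,7-dimethyl-2-(triethylsilyloxy)octa-3,7-dienal | COCC1=C[C@H](OC1=O)/C=C(\C)CC/C=C(/C)[C@@H](O[Si](CC)(CC)CC)C=O | intermediate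
19 | bis(diiodosamarium) enolate–alkoxide of the cyclised 13-methoxy lactone (not isolated) | COCC1=C(O[Sm](I)I)O[C@@H]2/C=C(\C)CC/C=C(/C)[C@@H](O[Si](CC)(CC)CC)[C@H](O[Sm](I)I)[C@@H]12 | intermediate
20 | (3aR,4R,5R,6Z,10E,11aR)-4-hydroxy-6,10-dimethyl-3-methylidene-5-(triethylsilyloxy)-3a,4,5,8,9,11a-hexahydrocyclodeca[b]furan-2(3H)-one (8α-hydroxy, 9β-silyloxy, trans-6,7-lactone) | C=C1C(=O)O[C@@H]2/C=C(\C)CC/C=C(/C)[C@@H](O[Si](CC)(CC)CC)[C@H](O)[C@@H]12 | intermediate
21 | methyl (2Z)-2-methylbut-2-enoate (methyl angelate) | C/C=C(/C)C(=O)OC | starting material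
22 | (2Z)-2-methylbut-2-en-1-ol | C/C=C(/C)CO | intermediate
23 | [(2R,3S)-2,3-dimethyloxiran-2-yl]methanol | OC[C@@]1(C)O[C@H]1C | intermediate
24 | (2S,3S)-2,3-dimethyloxirane-2-carboxylic acid | OC(=O)[C@@]1(C)O[C@H]1C | intermediate
25 | (2S,3S)-2,3-dimethyloxirane-2-carboxylic 2,4,6-trichlorobenzoic anhydride (not isolated) | O=C(OC(=O)[C@@]1(C)O[C@H]1C)c1c(Cl)cc(Cl)cc1Cl | intermediate
26 | (3aS,4R,5R,6Z,10E,11aR)-6,10-dimethyl-3-methylidene-2-oxo-5-(triethylsilyloxy)-2,3,3a,4,5,8,9,11a-octahydrocyclodeca[b]furan-4-yl (2S,3S)-2,3-dimethyloxirane-2-carboxylate | C=C1C(=O)O[C@@H]2/C=C(\C)CC/C=C(/C)[C@@H](O[Si](CC)(CC)CC)[C@H](OC(=O)[C@@]3(C)O[C@H]3C)[C@@H]12 | intermediate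
27 | (3aS,4R,5R,6Z,10E,11aR)-5-hydroxy-6,10-dimethyl-3-methylidene-2-oxo-2,3,3a,4,5,8,9,11a-octahydrocyclodeca[b]furan-4-yl (2S,3S)-2,3-dimethyloxirane-2-carboxylate (not isolated) | C=C1C(=O)O[C@@H]2/C=C(\C)CC/C=C(/C)[C@@H](O)[C@H](OC(=O)[C@@]3(C)O[C@H]3C)[C@@H]12 | intermediate
28 | (3aS,4R,5R,6Z,10E,11aR)-5-acetoxy-6,10-dimethyl-3-methylidene-2-oxo-2,3,3a,4,5,8,9,11a-octahydrocyclodeca[b]furan-4-yl (2S,3S)-2,3-dimethyloxirane-2-carboxylate (CNP0304643.2) | C=C1C(=O)O[C@@H]2/C=C(\C)CC/C=C(/C)[C@@H](OC(C)=O)[C@H](OC(=O)[C@@]3(C)O[C@H]3C)[C@@H]12 | target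

**Step count**

Total steps: 16 (two for ketone 3, nine in the main line to 20, three for acid 24, two to finish).
Longest linear sequence: 12 steps (steps 1, 2, 4–11, 15 and 16, from 1). The branch from 4 (steps 3–11, 15 and 16) is 11 steps.

**Three steps most likely to fail, with fallbacks**

Step 11 (radical ring closure). The ten-membered ring closure competes with intermolecular pinacol coupling, and the C8 configuration rests on a conformational argument only. If the ring forms but with the ketyl oxygen on the other face, the fallback sets out from 18. The step 11 conditions then give the C8 epimer (3aR,4S,5R,6Z,10E,11aR)-4-hydroxy-6,10-dimethyl-3-methylidene-5-(triethylsilyloxy)-3a,4,5,8,9,11a-hexahydrocyclodeca[b]furan-2(3H)-one F1. F1 is not acylated with retention but coupled with acid 24 under Mitsunobu conditions (PPh3, diisopropyl azodicarboxylate, toluene, 0 °C to rt), which installs the ester with inversion at C8 and comes back to the route at 26.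

Step 8 (directed hydroalumination–iodination). The vinylalanate carries a β-methoxy group and can collapse to an allenol, and the later methoxide loss in step 11 depends on this substituent. The fallback brings C13 in only after the radical ring closure and sets out from enal 11. ProPhenol/Me2Zn addition of methyl propiolate gives methyl (4R,5E,9Z,11R)-4-hydroxy-6,10-dimethyl-11,12-bis(triethylsilyloxy)dodeca-5,9-dien-2-ynoate F2. Semihydrogenation (H2, Pd/CaCO3–Pb(OAc)2 Lindlar catalyst, quinoline) and lactonisation of the Z-enoate give (5S)-5-[(1E,5Z,7R)-2,6-dimethyl-7,8-bis(triethylsilyloxy)octa-1,5-dien-1-yl]furan-2(5H)-one F3. Swern oxidation of the primary silyl ether as in step 10 gives (2R,3Z,7E)-3,7-dimethyl-8-[(2S)-5-oxo-2,5-dihydrofuran-2-yl]-2-(triethylsilyloxy)octa-3,7-dienal F4. The SmI2 ketyl cyclisation of step 11 is then run, and once the SmI2 is consumed the samarium enolate is trapped with Eschenmoser's salt (dimethylmethylideneammonium iodide), giving (3aR,4R,5R,6Z,10E,11aR)-3-[(dimethylamino)methyl]-4-hydroxy-6,10-dimethyl-5-(triethylsilyloxy)-3a,4,5,8,9,11a-hexahydrocyclodeca[b]furan-2(3H)-one F5. MeI then NaHCO3 eliminates trimethylamine and comes back to the route at 20.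

Step 10 (direct Swern oxidation of the silyl ether). The amine quench can epimerise C9 of the α-silyloxy β,γ-unsaturated aldehyde or C6 of the butenolide, and selectivity between the two silyl ethers may be incomplete. The fallback sets out from 17 and uses two neutral operations. HF·pyridine/pyridine (THF, −10 °C) removes only the primary silyl group to give (5R)-5-[(1E,5Z,7R)-8-hydroxy-2,6-dimethyl-7-(triethylsilyloxy)octa-1,5-dien-1-yl]-3-(methoxymethyl)furan-2(5H)-one F6. Dess–Martin periodinane with NaHCO3 (CH2Cl2, 0 °C) then comes back to the route at 18.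

**Further compounds**

F1 | step 11 | (3aR,4S,5R,6Z,10E,11aR)-4-hydroxy-6,10-dimethyl-3-methylidene-5-(triethylsilyloxy)-3a,4,5,8,9,11a-hexahydrocyclodeca[b]furan-2(3H)-one | C=C1C(=O)O[C@@H]2/C=C(\C)CC/C=C(/C)[C@@H](O[Si](CC)(CC)CC)[C@@H](O)[C@@H]12
F2 | step 8 | methyl (4R,5E,9Z,11R)-4-hydroxy-6,10-dimethyl-11,12-bis(triethylsilyloxy)dodeca-5,9-dien-2-ynoate | COC(=O)C#C[C@H](O)/C=C(\C)CC/C=C(/C)[C@@H](O[Si](CC)(CC)CC)CO[Si](CC)(CC)CC
F3 | step 8 | (5S)-5-[(1E,5Z,7R)-2,6-dimethyl-7,8-bis(triethylsilyloxy)octa-1,5-dien-1-yl]furan-2(5H)-one | O=C1C=C[C@H](O1)/C=C(\C)CC/C=C(/C)[C@@H](O[Si](CC)(CC)CC)CO[Si](CC)(CC)CC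
F4 | step 8 | (2R,3Z,7E)-3,7-dimethyl-8-[(2S)-5-oxo-2,5-dihydrofuran-2-yl]-2-(triethylsilyloxy)octa-3,7-dienal | O=C1C=C[C@H](O1)/C=C(\C)CC/C=C(/C)[C@@H](O[Si](CC)(CC)CC)C=O
F5 | step 8 | (3aR,4R,5R,6Z,10E,11aR)-3-[(dimethylamino)methyl]-4-hydroxy-6,10-dimethyl-5-(triethylsilyloxy)-3a,4,5,8,9,11a-hexahydrocyclodeca[b]furan-2(3H)-one (C3 epimers) | CN(C)CC1C(=O)O[C@@H]2/C=C(\C)CC/C=C(/C)[C@@H](O[Si](CC)(CC)CC)[C@H](O)[C@@H]12
F6 | step 10 | (5R)-5-[(1E,5Z,7R)-8-hydroxy-2,6-dimethyl-7-(triethylsilyloxy)octa-1,5-dien-1-yl]-3-(methoxymethyl)furan-2(5H)-one | COCC1=C[C@H](OC1=O)/C=C(\C)CC/C=C(/C)[C@@H](O[Si](CC)(CC)CC)CO
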